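**Retrosynthetic overview**
- The strategy rests on one feature: in the upper unit, O1–C2–C3–C4 of ring C fused to the 7,8-dioxygenated ring A is the skeleton of 7,8-dihydroxycoumarin with C4 as its β-carbon. The C4(upper)–C6(lower) diarylmethine bond is therefore cut as a conjugate arylation, and C2 of the lower unit is cut the same way as the β-carbon of a 7,8-dioxygenated chromone.
- Lower unit: the pyranone ring is closed first (chromone from gallacetophenone) and ring B enters at C2 by asymmetric 1,4-arylation. The C3 and C4 oxygens are relayed from C2 through the flav-3-ene by a Woodward cis-hydroxylation, and the C6 bromide becomes the boronate.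
- Upper unit: the lactone ring is bought as daphnetin and joined through C4. It is hydroxylated at C3, opened to a Weinreb amide to take up ring B, and reclosed last as the pyran ring by O1–C2 Mitsunobu etherification after chelation-controlled ketone reduction.
- End game: hydrogenolysis of eight benzyl ethers, then buffered fluoride.

Key step: step 13

Assumption (chemistry): the sense of induction of (R)-t-BuPyOx in step 5 and of (S)-Segphos in step 13 is assigned by analogy with simple chromones and coumarins. It would be checked on first use, and the antipodal ligand taken if the sense is reversed.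

Shorthand: Ar-L = (2R,3S,4R)-7,8-bis(benzyloxy)-2-[4-(benzyloxy)phenyl]-3,4-bis(tert-butyldimethylsilyloxy)chroman-6-yl (all-cis), the lower unit bonded through C6. Its C3 descriptor differs from that of diol 12 only because of the silyl ether; the spatial arrangement is unchanged.

**Route**

Step 1
Reactants: 1 2,3,4-trihydroxyacetophenone
Product: 2 3,4-bis(benzyloxy)-2-hydroxyacetophenone
Conditions: BnBr (2.1 equiv), K2CO3, acetone, reflux
Reagents that add atoms: benzyl bromide, BrCc1ccccc1
Why: Williamson etherification in which the 2-hydroxyl, hydrogen-bonded to the acetyl oxygen, is the least nucleophilic, so two equivalents of halide should stop at the 3,4-dibenzyl ether.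

Step 2
Reactants: 2 3,4-bis(benzyloxy)-2-hydroxyacetophenone
Product: 3 5-bromo-3,4-bis(benzyloxy)-2-hydroxyacetophenone
Conditions: NBS, MeCN, 0 °C to rt
Reagents that add atoms: N-bromosuccinimide, O=C1CCC(=O)N1Br
Why: electrophilic aromatic bromination at the only doubly activated open position, para to the free phenol and ortho to the 4-benzyloxy group; this carbon becomes C6 of the lower unit.

Step 3
Reactants: 3 5-bromo-3,4-bis(benzyloxy)-2-hydroxyacetophenone
Product: 4 (E)-enaminone of 3
Conditions: Me2NCH(OMe)2, toluene, 95 °C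
Reagents that add atoms: N,N-dimethylformamide dimethyl acetal, COC(OC)N(C)C
Why: enaminone condensation of the methyl ketone with the amide acetal, which supplies the future C2 of the chromone.

Step 4
Reactants: 4 (E)-enaminone
Product: 5 6-bromo-7,8-bis(benzyloxy)chromone
Conditions: conc. HCl, CH2Cl2, rt to 40 °C
Reagents that add atoms: none
Why: acid-promoted intramolecular oxa-Michael addition of the phenol to the enaminone followed by loss of dimethylamine, the standard chromone ring closure, which benzyl ethers tolerate.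

Step 5
Reactants: 5 6-bromo-7,8-bis(benzyloxy)chromone; 6 4-(benzyloxy)phenylboronic acid
Product: 7 (2S)-6-bromo-7,8,4'-tris(benzyloxy)flavanone
Conditions: Pd(OCOCF3)2 (10 mol %), (R)-t-BuPyOx (12 mol %), NH4PF6, H2O (5 equiv), ClCH2CH2Cl, 60 °C; work-up without base
Reagents that add atoms: none
Why: asymmetric conjugate arylation of the chromone in which palladium stays divalent palladium through transmetallation, insertion and protonolysis, so the C–Br bond is untouched, and the pyridine-oxazoline ligand selects the enantioface that gives C2 as 2S.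

Step 6
Reactants: 7 (2S)-flavanone
Product: 8 (2S,4S)-2,4-cis-flavan-4-ol
Conditions: NaBH4, THF/MeOH, −10 to 0 °C
Reagents that add atoms: none
Why: borohydride reduction of the aryl ketone by axial attack should give the 2,4-cis alcohol cold enough to avoid ring opening of the flavanone; the C4 centre is temporary.

Step 7
Reactants: 8 (2S,4S)-flavan-4-ol
Product: 9 (2S)-flav-3-ene
Conditions: Burgess reagent (MeO2CN−SO2N+Et3), toluene, 50 °C, dark, argon
Reagents that add atoms: none
Why: Burgess dehydration, a syn elimination of the derived sulfamate under neutral conditions, gives the C3=C4 alkene without the acid that would lead to flavylium salts or scramble C2.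

Step 8
Reactants: 9 (2S)-flav-3-ene
Product: 11 all-cis 4-hydroxyflavan-3-yl acetate (2R,3R,4R), via trans-iodoacetate 10 (not isolated)
Conditions: I2 (1.05 equiv), AgOAc (2.2 equiv), AcOH, rt, dark; then H2O (1.5 equiv), 50 °C
Reagents that add atoms: silver acetate, CC(=O)[O-].[Ag+]; water, O; iodine, II (held in 10 only)
Why: Woodward cis-hydroxylation in which the iodonium forms on the face away from the 2-aryl group, acetate opens it at benzylic C4, the acetate carbonyl displaces iodide at C3 with inversion and water collapses the acetoxonium, so both oxygens land on the aryl face and C3 and C4 are relayed from C2 (the 4-O-acetyl isomer, if formed, converges in step 9).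

Step 9
Reactants: 11 all-cis hydroxy acetate
Product: 12 (2R,3R,4R)-all-cis 3,4-diol, 6-bromide
Conditions: K2CO3 (0.2 equiv), MeOH, 0 °C to rt
Reagents that add atoms: none
Why: base-catalysed transesterification to methyl acetate frees the diol without touching any stereocentre.

Step 10
Reactants: 12 all-cis 3,4-diol
Product: 13 3,4-bis(tert-butyldimethylsilyl) ether, 6-bromide
Conditions: TBSOTf (3 equiv), 2,6-lutidine, CH2Cl2, −78 to 0 °C
Reagents that add atoms: tert-butyldimethylsilyl triflate, CC(C)(C)[Si](C)(C)OS(=O)(=O)C(F)(F)F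
Why: silylation with the silyl triflate and a hindered base is fast enough to cap both hindered cis hydroxyls, and from here the ionisable benzylic C4 oxygen is protected against acid.

Step 11
Reactants: 13 bis-silyl ether bromide
Product: 14 6-pinacolboronate of the lower unit (Ar-L–Bpin)
Conditions: PdCl2(dppf) (8 mol %), bis(pinacolato)diboron (2 equiv), KOAc (3 equiv), dioxane, 90 °C
Reagents that add atoms: bis(pinacolato)diboron, CC1(C)OB(OC1(C)C)B1OC(C)(C)C(C)(C)O1
Why: Miyaura borylation (oxidative addition of zerovalent palladium into C–Br, acetate-assisted transfer of boron, reductive elimination) fixes boron at C6 with benzyl and silyl ethers inert.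

Step 12
Reactants: 15 7,8-dihydroxycoumarin (daphnetin)
Product: 16 7,8-bis(benzyloxy)coumarin
Conditions: BnBr (2.5 equiv), K2CO3, DMF, 50 °C
Reagents that add atoms: benzyl bromide, BrCc1ccccc1
Why: Williamson etherification of both phenols; the coumarin lactone is stable to carbonate.

Step 13
Reactants: 14 lower-unit pinacolboronate (1 equiv); 16 7,8-bis(benzyloxy)coumarin (3 equiv)
Product: 17 (4R)-7,8-bis(benzyloxy)-4-(Ar-L)chroman-2-one
Conditions: Rh(acac)(C2H4)2 (5 mol %), (S)-Segphos (5.5 mol %), aq KOH (0.2 equiv), dioxane/H2O 10:1, 60 °C; pH 6 buffer work-up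
Reagents that add atoms: none
Why: Hayashi–Miyaura asymmetric 1,4-addition: the boronate passes its aryl group to a Segphos-bound hydroxo complex of monovalent rhodium, the aryl–rhodium adds across the coumarin C3=C4 bond, and water protonates the rhodium enolate to release the lactone and return the hydroxo complex. The closest known reaction is the rhodium/Segphos addition of arylboronic acids to coumarins giving 4-arylchroman-2-ones; here the aryl partner is a large ortho-alkoxy pinacol boronate and the acceptor a 7,8-dialkoxycoumarin. No ring closes in this step; it forms only the C4(upper)–C6(lower) bond. The one new stereocentre, C4 of the upper unit, is set by the bisphosphine, because the stereocentres of 14 lie too far from the reacting carbon to steer it. The step needs enantioface selectivity at C3=C4, 1,4- over 1,2-addition and a fixed site on the lower ring; the ligand and the cis-locked aryl enoate secure the first two and the boron at C6 the third. Hydroxide is kept substoichiometric so the aryl lactone is not saponified, and because the bond forms under basic conditions no C4 cation arises next to the ionisable C4 silyl ether of the lower unit.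

Step 14
Reactants: 17 4-aryl-3,4-dihydrocoumarin
Product: 19 trans-3-hydroxy-4-aryl lactone (3R,4R), via potassium enolate 18 (not isolated)
Conditions: KN(SiMe3)2 (1.1 equiv), THF, −78 °C; then 2-(phenylsulfonyl)-3-phenyloxaziridine, −78 °C; NH4Cl quench at −78 °C
Reagents that add atoms: 2-(phenylsulfonyl)-3-phenyloxaziridine, O=S(=O)(N1OC1c1ccccc1)c1ccccc1; potassium bis(trimethylsilyl)amide, C[Si](C)(C)[N-][Si](C)(C)C.[K+] (potassium held in 18 only)
Why: oxaziridine hydroxylation of the lactone enolate, in which the oxidant approaches the face opposite the pseudoaxial 4-aryl group so the C3 oxygen enters trans to it, with −78 °C keeping the aryl-ester enolate from collapsing to a ketene.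

Step 15
Reactants: 19 trans-3-hydroxy lactone
Product: 20 trans-3-benzyloxy-4-aryl lactone (3R,4R)
Conditions: Ag2O (3 equiv), BnBr (3 equiv), CH2Cl2, 4 Å sieves, rt, dark
Reagents that add atoms: benzyl bromide, BrCc1ccccc1
Why: silver-oxide-mediated O-benzylation, a neutral Williamson variant, avoids the strong base that would epimerise C3 or open the lactone.

Step 16
Reactants: 20 trans-3-benzyloxy lactone
Product: 21 ring-opened N-methoxy-N-methylamide (2R,3R) bearing the free ring-A phenol
Conditions: MeNH(OMe)·HCl (3 equiv), i-PrMgCl (6 equiv), THF, −20 to 0 °C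
Reagents that add atoms: N,O-dimethylhydroxylamine hydrochloride, CNOC.Cl
Why: aminolysis of the aryl lactone by the magnesium amide (Weinreb amide formation) is easy because the phenoxide is a good leaving group, and the low temperature keeps the α-benzyloxy centre intact.

Step 17
Reactants: 21 Weinreb amide; 22 4-bromo-1,2-bis(benzyloxy)benzene
Product: 24 α-benzyloxy aryl ketone (2R,3R) bearing the free ring-A phenol, via 3,4-bis(benzyloxy)phenyllithium 23 (not isolated)
Conditions: 22 (3.2 equiv), n-BuLi (3.0 equiv), THF, −78 °C; then 21, −78 to −40 °C; aq NH4Cl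
Reagents that add atoms: n-butyllithium, [Li]CCCC (lithium held in 23 only)
Why: the aryllithium from bromine–lithium exchange adds once to the Weinreb amide because the chelated tetrahedral intermediate holds until the quench, one equivalent being spent on the phenol; ring B of the upper unit arrives here.

Step 18
Reactants: 24 α-benzyloxy aryl ketone
Product: 25 anti benzylic alcohol (1S,2R,3R)
Conditions: Zn(BH4)2 (excess), Et2O, −40 to 0 °C; aq NH4Cl
Reagents that add atoms: none
Why: Cram-chelate controlled reduction in which zinc bridges the carbonyl and the α-benzyloxy oxygen and hydride arrives from the side of the C2 hydrogen, setting the carbinol anti to the benzyloxy group, while any cyclic hemiketal tautomer reacts through the open ketone.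

Step 19
Reactants: 25 anti benzylic alcohol
Product: 26 fully protected dimer (upper unit 2,3-cis-3,4-trans)
Conditions: PPh3 (1.5 equiv), DIAD (1.5 equiv), toluene/THF, −20 °C to rt
Reagents that add atoms: none
Why: intramolecular Mitsunobu etherification in which the ring-A phenol displaces the oxyphosphonium by a 6-exo-tet SN2 attack with inversion at the benzylic carbon, turning the 1,2-anti alcohol into the 2,3-cis pyran ring, with an apolar medium and low temperature chosen to suppress ionisation.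

Step 20
Reactants: 26 fully protected dimer
Product: 27 octaphenol with the lower 3,4-bis(silyl) ether intact
Conditions: H2 (1 atm), Pd(OH)2 on carbon, THF/MeOH, rt
Reagents that add atoms: none
Why: hydrogenolysis of the eight benzyl ethers, in which the cyclic C2–O1 bonds resist cleavage at one atmosphere and the benzylic C4 oxygen of the lower unit is shielded as its silyl ether.

Step 21
Reactants: 27 octaphenol bis-silyl ether
Product: 28 target CNP0174688.1
Conditions: HF·pyridine, excess pyridine, THF, 0 °C to rt, argon; direct loading on Sephadex LH-20, no acidic work-up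
Reagents that add atoms: none
Why: fluoride cleavage of the two silyl ethers at near-neutral pH neither oxidises the polyphenol (no base, no air) nor ionises the free benzylic C4 hydroxyl (no free acid).

**Compound list**

1 | 2,3,4-trihydroxyacetophenone | CC(=O)c1ccc(O)c(O)c1O | starting material
2 | 1-[3,4-bis(benzyloxy)-2-hydroxyphenyl]ethanone | CC(=O)c1ccc(OCc2ccccc2)c(OCc2ccccc2)c1O | intermediate
3 | 1-[3,4-bis(benzyloxy)-5-bromo-2-hydroxyphenyl]ethanone | CC(=O)c1cc(Br)c(OCc2ccccc2)c(OCc2ccccc2)c1O | intermediate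
4 | (E)-1-[3,4-bis(benzyloxy)-5-bromo-2-hydroxyphenyl]-3-(dimethylamino)prop-2-en-1-one | CN(C)/C=C/C(=O)c1cc(Br)c(OCc2ccccc2)c(OCc2ccccc2)c1O | intermediate
5 | 7,8-bis(benzyloxy)-6-bromochromen-4-one | O=c1ccoc2c1cc(Br)c(OCc1ccccc1)c2OCc1ccccc1 | intermediate
6 | 4-(benzyloxy)phenylboronic acid | OB(O)c1ccc(OCc2ccccc2)cc1 | starting material
7 | (2S)-7,8-bis(benzyloxy)-2-[4-(benzyloxy)phenyl]-6-bromochroman-4-one | O=C1C[C@@H](c2ccc(OCc3ccccc3)cc2)Oc2c1cc(Br)c(OCc1ccccc1)c2OCc1ccccc1 | intermediate
8 | (2S,4S)-7,8-bis(benzyloxy)-2-[4-(benzyloxy)phenyl]-6-bromochroman-4-ol (2,4-cis) | c1ccccc1COc1ccc([C@H]2Oc3c(cc(Br)c(OCc4ccccc4)c3OCc3ccccc3)[C@@H](O)C2)cc1 | intermediate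
9 | (2S)-7,8-bis(benzyloxy)-2-[4-(benzyloxy)phenyl]-6-bromo-2H-chromene | c1ccccc1COc1ccc([C@H]2Oc3c(cc(Br)c(OCc4ccccc4)c3OCc3ccccc3)C=C2)cc1 | intermediate
10 | 7,8-bis(benzyloxy)-2-[4-(benzyloxy)phenyl]-6-bromo-3-iodochroman-4-yl acetate, iodine trans to the 2-aryl group and to the 4-acetoxy group | c1ccccc1COc1ccc([C@H]2Oc3c(cc(Br)c(OCc4ccccc4)c3OCc3ccccc3)[C@@H](OC(C)=O)[C@@H]2I)cc1 | intermediate
11 | (2R,3R,4R)-7,8-bis(benzyloxy)-2-[4-(benzyloxy)phenyl]-6-bromo-4-hydroxychroman-3-yl acetate (all-cis) | c1ccccc1COc1ccc([C@H]2Oc3c(cc(Br)c(OCc4ccccc4)c3OCc3ccccc3)[C@@H](O)[C@H]2OC(C)=O)cc1 | intermediate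
12 | (2R,3R,4R)-7,8-bis(benzyloxy)-2-[4-(benzyloxy)phenyl]-6-bromochroman-3,4-diol (all-cis) | c1ccccc1COc1ccc([C@H]2Oc3c(cc(Br)c(OCc4ccccc4)c3OCc3ccccc3)[C@@H](O)[C@H]2O)cc1 | intermediate
13 | (2R,3S,4R)-7,8-bis(benzyloxy)-2-[4-(benzyloxy)phenyl]-6-bromo-3,4-bis(tert-butyldimethylsilyloxy)chroman (all-cis) | c1ccccc1COc1ccc([C@H]2Oc3c(cc(Br)c(OCc4ccccc4)c3OCc3ccccc3)[C@@H](O[Si](C)(C)C(C)(C)C)[C@H]2O[Si](C)(C)C(C)(C)C)cc1 | intermediate
14 | Ar-L–B(pin): 2-(Ar-L)-4,4,5,5-tetramethyl-1,3,2-dioxaborolane | c1ccccc1COc1ccc([C@H]2Oc3c(cc(B4OC(C)(C)C(C)(C)O4)c(OCc4ccccc4)c3OCc3ccccc3)[C@@H](O[Si](C)(C)C(C)(C)C)[C@H]2O[Si](C)(C)C(C)(C)C)cc1 | intermediate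
15 | 7,8-dihydroxycoumarin (daphnetin) | O=c1ccc2ccc(O)c(O)c2o1 | starting material
16 | 7,8-bis(benzyloxy)coumarin | O=c1ccc2ccc(OCc3ccccc3)c(OCc3ccccc3)c2o1 | intermediate
17 | (4R)-7,8-bis(benzyloxy)-4-(Ar-L)chroman-2-one | c1ccccc1COc1ccc([C@H]2Oc3c(cc([C@H]4c5ccc(OCc6ccccc6)c(OCc6ccccc6)c5OC(=O)C4)c(OCc4ccccc4)c3OCc3ccccc3)[C@@H](O[Si](C)(C)C(C)(C)C)[C@H]2O[Si](C)(C)C(C)(C)C)cc1 | intermediate
18 | potassium enolate of 17 (potassium 7,8-bis(benzyloxy)-4-(Ar-L)-4H-chromen-2-olate) | c1ccccc1COc1ccc([C@H]2Oc3c(cc([C@H]4c5ccc(OCc6ccccc6)c(OCc6ccccc6)c5OC([O-])=C4)c(OCc4ccccc4)c3OCc3ccccc3)[C@@H](O[Si](C)(C)C(C)(C)C)[C@H]2O[Si](C)(C)C(C)(C)C)cc1.[K+] | intermediate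
19 | (3R,4R)-7,8-bis(benzyloxy)-3-hydroxy-4-(Ar-L)chroman-2-one (3,4-trans) | c1ccccc1COc1ccc([C@H]2Oc3c(cc([C@H]4c5ccc(OCc6ccccc6)c(OCc6ccccc6)c5OC(=O)[C@@H]4O)c(OCc4ccccc4)c3OCc3ccccc3)[C@@H](O[Si](C)(C)C(C)(C)C)[C@H]2O[Si](C)(C)C(C)(C)C)cc1 | intermediate
20 | (3R,4R)-3,7,8-tris(benzyloxy)-4-(Ar-L)chroman-2-one (3,4-trans) | c1ccccc1COc1ccc([C@H]2Oc3c(cc([C@H]4c5ccc(OCc6ccccc6)c(OCc6ccccc6)c5OC(=O)[C@@H]4OCc4ccccc4)c(OCc4ccccc4)c3OCc3ccccc3)[C@@H](O[Si](C)(C)C(C)(C)C)[C@H]2O[Si](C)(C)C(C)(C)C)cc1 | intermediate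
21 | (2R,3R)-2-(benzyloxy)-3-[3,4-bis(benzyloxy)-2-hydroxyphenyl]-3-(Ar-L)-N-methoxy-N-methylpropanamide | c1ccccc1COc1ccc([C@H]2Oc3c(cc([C@@H](c5ccc(OCc6ccccc6)c(OCc6ccccc6)c5O)[C@@H](OCc5ccccc5)C(=O)N(C)OC)c(OCc4ccccc4)c3OCc3ccccc3)[C@@H](O[Si](C)(C)C(C)(C)C)[C@H]2O[Si](C)(C)C(C)(C)C)cc1 | intermediate
22 | 4-bromo-1,2-bis(benzyloxy)benzene | Brc1ccc(OCc2ccccc2)c(OCc2ccccc2)c1 | starting material
23 | 3,4-bis(benzyloxy)phenyllithium | [Li]c1ccc(OCc2ccccc2)c(OCc2ccccc2)c1 | intermediate
24 | (2R,3R)-2-(benzyloxy)-1-[3,4-bis(benzyloxy)phenyl]-3-[3,4-bis(benzyloxy)-2-hydroxyphenyl]-3-(Ar-L)propan-1-one | c1ccccc1COc1ccc([C@H]2Oc3c(cc([C@@H](c5ccc(OCc6ccccc6)c(OCc6ccccc6)c5O)[C@@H](OCc5ccccc5)C(=O)c5ccc(OCc6ccccc6)c(OCc6ccccc6)c5)c(OCc4ccccc4)c3OCc3ccccc3)[C@@H](O[Si](C)(C)C(C)(C)C)[C@H]2O[Si](C)(C)C(C)(C)C)cc1 | intermediate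
25 | (1S,2R,3R)-2-(benzyloxy)-1-[3,4-bis(benzyloxy)phenyl]-3-[3,4-bis(benzyloxy)-2-hydroxyphenyl]-3-(Ar-L)propan-1-ol (1,2-anti) | c1ccccc1COc1ccc([C@H]2Oc3c(cc([C@@H](c5ccc(OCc6ccccc6)c(OCc6ccccc6)c5O)[C@@H](OCc5ccccc5)[C@@H](O)c5ccc(OCc6ccccc6)c(OCc6ccccc6)c5)c(OCc4ccccc4)c3OCc3ccccc3)[C@@H](O[Si](C)(C)C(C)(C)C)[C@H]2O[Si](C)(C)C(C)(C)C)cc1 | intermediate
26 | (2R,3R,4R)-3,7,8-tris(benzyloxy)-2-[3,4-bis(benzyloxy)phenyl]-4-(Ar-L)chroman (2,3-cis-3,4-trans) | c1ccccc1COc1ccc([C@H]2Oc3c(cc([C@H]4c5ccc(OCc6ccccc6)c(OCc6ccccc6)c5O[C@H](c5ccc(OCc6ccccc6)c(OCc6ccccc6)c5)[C@@H]4OCc4ccccc4)c(OCc4ccccc4)c3OCc3ccccc3)[C@@H](O[Si](C)(C)C(C)(C)C)[C@H]2O[Si](C)(C)C(C)(C)C)cc1 | intermediate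
27 | target with the lower-unit 3- and 4-hydroxyls as tert-butyldimethylsilyl ethers, all eight phenols free (upper 2R,3R,4S; lower 2R,3S,4R) | Oc1ccc([C@H]2Oc3c(cc([C@H]4c5ccc(O)c(O)c5O[C@H](c5ccc(O)c(O)c5)[C@@H]4O)c(O)c3O)[C@@H](O[Si](C)(C)C(C)(C)C)[C@H]2O[Si](C)(C)C(C)(C)C)cc1 | intermediate
28 | CNP0174688.1: (2R,3R,4S)-2-(3,4-dihydroxyphenyl)-3,7,8-trihydroxychroman-4-yl bonded to C6 of (2R,3R,4R)-2-(4-hydroxyphenyl)chroman-3,4,7,8-tetrol | Oc1ccc([C@H]2Oc3c(cc([C@H]4c5ccc(O)c(O)c5O[C@H](c5ccc(O)c(O)c5)[C@@H]4O)c(O)c3O)[C@@H](O)[C@H]2O)cc1 | target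

**Step count**

Total: 21 steps. Longest linear sequence: 20 steps (steps 1–11 and 13–21, from 1 to 28); step 12 is a one-step branch.

**Three steps most likely to fail**

1. Step 13 (key step). The hindered ortho-benzyloxy aryl group may pass from boron to rhodium so slowly that protodeboronation and hydroxide opening of the lactone outrun the addition, or the catalyst may give weak facial control on this crowded pair. Fallback, setting out from bromide 13 and coming back at 17: bromine–lithium exchange with t-BuLi (THF, −78 °C) gives the lower-unit aryllithium F1, which is transmetallated with MgBr2·OEt2 to the arylmagnesium bromide F2 and added to coumarin 16 in the presence of CuBr·SMe2 (organocopper conjugate addition, −40 to 0 °C, NH4Cl quench). The substrate offers no facial control, so 17 should form together with its epimer at the new diarylmethine carbon, the (4S)-lactone F3. The two are diastereomers because the lower unit is a single enantiomer; 17 is separated by chromatography and the route continues at step 14.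

2. Step 8. Ionisation at the activated benzylic C4 in warm acetic acid, or iodination of the electron-rich rings, may break the relay that places both oxygens on the aryl face. Fallback, setting out from flavene 9 and coming back at 12: NBS in aqueous acetone with NaHCO3 at 0 °C gives the bromohydrin F4 (bromine at C3 anti to the 2-aryl group, hydroxyl at C4 on the aryl face), which is purified. Boc2O with DMAP converts it into the tert-butyl carbonate F5. AgOTf with 2,6-lutidine in CH2Cl2 then lets the carbonate carbonyl displace bromide at C3 with inversion and loss of isobutene, giving the all-cis cyclic carbonate F6. K2CO3 in methanol releases diol 12.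

3. Step 19. The oxyphosphonium sits on a 3,4-dibenzyloxybenzylic carbon and may ionise, so that closure runs through a cation and the inversion is lost (2,3-trans ring) or elimination competes. Fallback, setting out from ketone 24 and coming back at 26, closing the ring at the aryl carbon instead so that the benzylic centre is never substituted: the ring-A phenol is converted into the aryl triflate F7 (PhNTf2, Et3N, DMAP, CH2Cl2). Non-chelating Felkin–Anh reduction with KBH(s-Bu)3 in THF at −78 °C gives the 1,2-syn alcohol F8. Intramolecular C–O coupling (Pd(OAc)2, 2-(di-tert-butylphosphino)-1,1'-binaphthyl, Cs2CO3, toluene, 80 °C; oxidative addition of zerovalent palladium into the aryl triflate, alkoxide binding, reductive elimination) forms the O1–C8a bond with retention at C2 and gives 26.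

**Further compounds**

F1 | step 13 | lower-unit aryllithium (6-lithio analogue of 13) | c1ccccc1COc1ccc([C@H]2Oc3c(cc([Li])c(OCc4ccccc4)c3OCc3ccccc3)[C@@H](O[Si](C)(C)C(C)(C)C)[C@H]2O[Si](C)(C)C(C)(C)C)cc1
F2 | step 13 | lower-unit arylmagnesium bromide (Ar-L–MgBr) | c1ccccc1COc1ccc([C@H]2Oc3c(cc([Mg]Br)c(OCc4ccccc4)c3OCc3ccccc3)[C@@H](O[Si](C)(C)C(C)(C)C)[C@H]2O[Si](C)(C)C(C)(C)C)cc1
F3 | step 13 | (4S)-7,8-bis(benzyloxy)-4-(Ar-L)chroman-2-one, the C4 epimer of 17 | c1ccccc1COc1ccc([C@H]2Oc3c(cc([C@@H]4c5ccc(OCc6ccccc6)c(OCc6ccccc6)c5OC(=O)C4)c(OCc4ccccc4)c3OCc3ccccc3)[C@@H](O[Si](C)(C)C(C)(C)C)[C@H]2O[Si](C)(C)C(C)(C)C)cc1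
F4 | step 8 | 7,8-bis(benzyloxy)-2-[4-(benzyloxy)phenyl]-3,6-dibromochroman-4-ol, 3-bromine trans to the 2-aryl group, 4-hydroxyl cis to it | c1ccccc1COc1ccc([C@H]2Oc3c(cc(Br)c(OCc4ccccc4)c3OCc3ccccc3)[C@@H](O)[C@@H]2Br)cc1
F5 | step 8 | tert-butyl carbonate of F4 at the 4-hydroxyl | c1ccccc1COc1ccc([C@H]2Oc3c(cc(Br)c(OCc4ccccc4)c3OCc3ccccc3)[C@@H](OC(=O)OC(C)(C)C)[C@@H]2Br)cc1
F6 | step 8 | all-cis 3,4-cyclic carbonate of diol 12 | c1ccccc1COc1ccc([C@H]2Oc3c(cc(Br)c(OCc4ccccc4)c3OCc3ccccc3)[C@H]5OC(=O)O[C@@H]25)cc1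
F7 | step 19 | aryl triflate of ketone 24 (ring-A phenol as trifluoromethanesulfonate) | c1ccccc1COc1ccc([C@H]2Oc3c(cc([C@@H](c5ccc(OCc6ccccc6)c(OCc6ccccc6)c5OS(=O)(=O)C(F)(F)F)[C@@H](OCc5ccccc5)C(=O)c5ccc(OCc6ccccc6)c(OCc6ccccc6)c5)c(OCc4ccccc4)c3OCc3ccccc3)[C@@H](O[Si](C)(C)C(C)(C)C)[C@H]2O[Si](C)(C)C(C)(C)C)cc1
F8 | step 19 | (1R,2R,3S)-1,2-syn alcohol from F7, the carbinol epimer of 25 as its aryl triflate | c1ccccc1COc1ccc([C@H]2Oc3c(cc([C@@H](c5ccc(OCc6ccccc6)c(OCc6ccccc6)c5OS(=O)(=O)C(F)(F)F)[C@@H](OCc5ccccc5)[C@H](O)c5ccc(OCc6ccccc6)c(OCc6ccccc6)c5)c(OCc4ccccc4)c3OCc3ccccc3)[C@@H](O[Si](C)(C)C(C)(C)C)[C@H]2O[Si](C)(C)C(C)(C)C)cc1
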